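The readings are calculated for substances that don't exist; noise was put on by code.

Amounts of target at the end of the feed stand well clear of the scatter in the earlier runs: green ends at 8.0% and red at 11.6%, and the smaller of these is still 16.0 times the scatter of a reading.

| flask | substrate | coupling partner | remark | time |
|---|---|---|---|---|
| green | 0.17 M (fed, over 25 h) | 1.5 equiv | run made earlier |  |
| red | 0.38 M (fed, over 25 h) | 1.5 equiv | run made earlier |  |
| teal | 0.25 M (fed, over 25 h) | 3 equiv | run made earlier |  |
| flask | 0.25 M (fed, over 25 h) | 1.50 equiv |  | 25 h |

| run | time / h | target / % |
|---|---|---|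
| green | 5.00 | 0 |
| green | 10.0 | 2.5 |
| green | 15.0 | 3.6 |
| green | 20.0 | 5.7 |
| green | 25.0 | 8.0 |
| red | 2.00 | 0 |
| red | 4.00 | 0.6 |
| red | 8.00 | 2.3 |
| red | 12.0 | 4.3 |
| red | 25.0 | 11.6 |
| teal | 5.00 | 1.2 |
| teal | 10.0 | 3.3 |
| teal | 15.0 | 5.4 |
| teal | 20.0 | 9.3 |
| teal | 25.0 | 13.2 |

(standard deviation of a reading: 0.5 percentage points)

- what may be going on: intermediate C <-> target; intermediate D -> decomposed reagent; intermediate A -> intermediate D; coupling partner + intermediate D <-> intermediate E; substrate + coupling partner <-> intermediate B; substrate -> intermediate A; substrate + coupling partner -> intermediate C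
- percentages count the whole charge, also what has not yet gone in

* amount of target in percent of the substrate charged, at 80 min, 6.0 h and 25 h

A rule of thumb serves here. Green and red share the feed time and the equivalents, so we treat the end amount as a power of the charged c(substrate). We call that power the yield order, reckoned as the logarithm of the ratio of the end amounts over the logarithm of the ratio of the charges; it comes to 0.462. This flask has the same feed time and equivalents, and its charge lies between theirs, so scaling up from green by 1.47 to the power 0.462 gives us 9.56% at 25 h.

The rule has a border in time. Red at 4.00 h reads 0.6%, which is 1.20 times the scatter, so a ratio of readings that early carries little weight. The 80 min asked for is a third of that time, and it comes before the first reading of each earlier run. At 5.00 h, green reads 0% and teal 1.2%, so the value at 6.0 h is a judgement from neighbours, and we commit firmly to the value at 25 h.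

The forecast gives 0.05%, 1% and 9.6%, noting that “The curves show an induction period”; its last value stands where ours does.

The flask gives 0.0132%, 0.670% and 9.79%, the last lying 0.23 percentage points above our reckoning, less than the scatter.

    intermediate C ⇌ target (K = 0.420, k = 0.0460 h⁻¹)
    intermediate D → decomposed reagent (k = 0.0670 h⁻¹)
    intermediate A → intermediate D (k = 0.00240 h⁻¹)
    coupling partner + intermediate D ⇌ intermediate E (K = 6.30 L mol⁻¹, k = 0.00930 L mol⁻¹ h⁻¹)
    substrate + coupling partner ⇌ intermediate B (K = 2.50 L mol⁻¹, k = 0.130 L mol⁻¹ h⁻¹)
    substrate → intermediate A (k = 0.140 h⁻¹)
    substrate + coupling partner → intermediate C (k = 0.580 L mol⁻¹ h⁻¹)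

At 25.0 h this flask holds 9.79% of target beside 35.4% of intermediate C, a ratio of 0.277, below the equilibrium constant 0.42 of the step from intermediate C to target. Teal has this flask's charge of substrate and twice the equivalents; carrying the yield order 0.462 over from the charge, where it was read, to the equivalents takes this flask's end amount to 13.5%, and teal reads 13.2%.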